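## The problem

The target 17 is (3S,4R)-3-[(S)-hydroxy(4-hydroxy-3-methoxyphenyl)methyl]-4-(4-hydroxy-3-methoxybenzyl)dihydrofuran-2(3H)-one; the lactone is numbered O1, C2 (carbonyl), C3, C4, C5, with C7′ the carbinol carbon on C3 and C7 the benzylic CH2 on C4. One γ-lactone carries three contiguous stereocentres: C4 in the ring, C3 next to the carbonyl, and the exocyclic benzylic carbinol C7′. C3 and C4 are trans, the preferred arrangement, so C4 can direct C3, but nothing in the ring reliably directs C7′, which is why enolate aldol routes to this array tend to give both C7′ epimers. The compound is fragile: as a β-hydroxy lactone it can undergo retro-aldol cleavage or dehydration to the benzylidene lactone under base, its C7′–O bond is para to a phenol and can ionise through a quinone methide, and both guaiacyl phenols are easily oxidised. The enabling feature is that C2 is a carbonyl carbon between O1 and C3, while C3 and C7′ bear vicinal carbon and oxygen substituents. C2, O1 and the C7′ oxygen can therefore be read as CO, an alcohol and an oxygen nucleophile added across a C3=C7′ styrene tethered through the C5 hydroxyl. An (E)-alkene then encodes the C3/C7′ relationship, and only C4 has to be installed beforehand, as (R), with the phenols masked through an oxidative step.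

## Retrosynthesis

**Unmasking: 17 from 16, 16 from 15.** The last operations only remove protecting groups. The C7′ acetate of 15 is cleaved first, while both phenols are still silylated, because a free para-phenoxide would expel a C7′ acetate as a quinone methide. The aryl silyl ethers of 16 are then removed with buffered fluoride so that no alkoxide or phenoxide able to trigger retro-aldol cleavage is generated. Triisopropylsilyl ethers are used instead of the more common tert-butyldimethylsilyl ethers because they must survive amide bases, a borohydride, a hypervalent iodine oxidant and carbonate methanolysis.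

**Carbonylative difunctionalisation: 15 from 13 and 14.** Three bonds are cut at once: C2–O1, C2–C3 and C7′–O. This returns the lactone acetate 15 to the acyclic (R,E)-alkenol 13, carbon monoxide 14 and an acetate from the oxidant. The neighbouring cut, C3–C7′ by a lactone enolate aldol, leaves C7′ uncontrolled. The cut chosen here ties C7′ to C3 through the alkene geometry and removes the ring and two stereocentres in one step. The forward reaction must add the acyl carbon and the acetate anti across the E-alkene, close the ring 5-exo, place C7′ trans to the C4 substituent, and outrun β-hydride elimination. Compound 13 has one stereocentre, no ring, and is made of two vanillin-derived arenes.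

**The C4 stereocentre: 13 from 12, 12 from 10 and 4.** Alkenol 13 is the reduction product of imide 12, so C5 is carried at the acyl oxidation level as an oxazolidinone imide. The C4–C7 bond is then cut: 12 arises by alkylating the dienolate of the (E)-4-arylbut-3-enoyl imide 10 with benzylic bromide 4. This places the only pre-installed stereocentre under auxiliary control and gives crystallisable, diastereomerically purifiable intermediates. The forward reaction needs α-regioselectivity on a dienolate and retention of the E-styrene. With the (R)-auxiliary 8 the new centre is (R), because the styrenyl arm outranks the arylmethyl arm.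

**The styrene: 10 from 7 and 8, 7 from 2 and 5.** Imide 10 is the N-acyl derivative of auxiliary 8 and acid 7. The C3=C7′ double bond of 7 is cut by a Wittig disconnection to the silylated vanillin 2 and the carboxyethyl phosphonium salt 5, whose carboxylate ylide is E-selective with aromatic aldehydes. The alkene is conjugated to the arene and not to the carboxyl, so it has no thermodynamic reason to migrate.

**The electrophile: 4 from 3, 3 from 2, 2 from 1.** Bromide 4 is reached from the same aldehyde 2 by reduction to alcohol 3 and bromination. Both aryl units therefore come from vanillin 1 through one silylation.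

## Roads not taken

Alternative 1: The C3–C4 bond and both benzylic C–O bonds are cut together. Forward, (E)-ferulic acid A1 is oxidised with FeCl3 and O2, or with a laccase, to phenoxyl radicals that couple at their β-carbons; each carboxyl then adds to the opposite quinone methide to give the cis-fused exo,exo-dilactone A2. This is very economical: one step from a commodity acid forms the central C–C bond, both C–O bonds and the relative configuration of all three future stereocentres, with no protecting groups. For this target it has three weaknesses. A2 is formed as a racemate. The radical coupling also gives other dimer types. A2 is C2-symmetric, so reaching the target means hydrogenolysing exactly one of two equivalent benzylic C–O bonds and reducing exactly one of two equivalent carboxyl carbons to the C5 methylene, on a substrate with labile para-hydroxybenzylic lactone linkages. In step count and cost this road is better than the chosen plan. The chosen plan sets against it absolute control at C4 and a C7/C7′ differentiation built in from the start instead of a late statistical desymmetrisation.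

Alternative 2: The O1–C5 bond is cut by a Baeyer–Villiger retron. O-Silyl eugenol A3 would give the 3-(arylmethyl)cyclobutanone A4 by dichloroketene cycloaddition and dechlorination. Aqueous H2O2 with a chiral BINOL-derived phosphoric acid, or a Baeyer–Villiger monooxygenase, would then insert oxygen into one enantiotopic C–C bond to give the (R)-lactone A5. Every step is precedented, the chirality is catalytic, and A5 is reached in about three steps. The weak point is that the key step sets only C4, and enantioselection on a 3-benzyl cyclobutanone, whose prochiral centre is one carbon removed from the arene, is usually less complete than on 3-aryl analogues. C3 and C7′ would then come from an aldol reaction of A5 with aldehyde 2, which is reliably trans at C3/C4 but does not control C7′. This road carries less risk than the chosen plan, and is in substance the fallback held for step 8. The chosen plan sets against it that C3 and C7′ are formed together, stereospecifically, from an alkene geometry, and that C4 is secured through separable diastereomers.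

Alternative 3: The C4–C5 bond is cut. The silylated vanillin A6 and the (S)-oxazolidinone imide A7, the analogue of 10 that carries the mirror-image auxiliary and a tert-butyldimethylsilyl ether, would be joined in a syn-selective boron aldol reaction. Silylation of the new hydroxyl, auxiliary removal and esterification would then give the iodomethyl ester A8. The mirror-image auxiliary is needed because the auxiliary of 10 would deliver the enantiomeric syn aldol. With Et3B, O2 and (Me3Si)3SiH, A8 would give an acyloxymethyl radical that adds 5-exo to C4 of the styrene; reduction of the benzylic C7 radical would give the tris-silyl lactone A9. Its merit is that C3 and C7′ come from one of the most reliable asymmetric reactions available, which is more certain for C7′ than the chosen plan. The weak points are in the ring closure and the handling. The radical sits on the alkoxy carbon of an ester and can reach C4 only through the disfavoured s-cis ester conformer, so simple reduction competes. Iodomethyl esters are labile alkylating agents. The β-silyloxy α-styryl acyl unit is prone to retro-aldol cleavage and double-bond migration during auxiliary removal. C4 is set only by 1,2-induction. The sequence is no shorter than the chosen plan. The chosen plan sets against it a C4 centre fixed by the auxiliary and a ring closure that uses CO as the one-carbon unit with no tether conformational penalty.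

Key step: step 8

Assumption: both phenols are carried as triisopropylsilyl ethers throughout, a choice of protecting group that leaves the bonds formed in the key step unchanged; the target is the (3S,4R,7′S) isomer with a trans C3/C4 lactone.

## Route

Step 1
Reactants: 1 vanillin (4-hydroxy-3-methoxybenzaldehyde)
Product: 2 3-methoxy-4-(triisopropylsilyloxy)benzaldehyde
Conditions: TIPSCl, imidazole, DMF, 0 °C to rt
Reagents that add atoms: triisopropylsilyl chloride, CC(C)[Si](Cl)(C(C)C)C(C)C
Why: Phenol silylation (silyl ether formation with imidazole as base and nucleophilic catalyst); the triisopropylsilyl ether is chosen because it has to survive amide bases, LiBH4, PhI(OAc)2 and carbonate methanolysis later.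

Step 2
Reactants: 2 3-methoxy-4-(triisopropylsilyloxy)benzaldehyde
Product: 3 [3-methoxy-4-(triisopropylsilyloxy)phenyl]methanol
Conditions: NaBH4, EtOH–THF, 0 °C
Reagents that add atoms: none
Why: Borohydride reduction of the aryl aldehyde; the aryl silyl ether is inert under these cold, brief conditions.

Step 3
Reactants: 3 [3-methoxy-4-(triisopropylsilyloxy)phenyl]methanol
Product: 4 [4-(bromomethyl)-2-methoxyphenoxy]triisopropylsilane
Conditions: CBr4, PPh3, CH2Cl2, 0 °C
Reagents that add atoms: carbon tetrabromide, BrC(Br)(Br)Br
Why: Appel bromination converts the electron-rich benzylic alcohol into the bromide under neutral conditions that spare the silyl ether; the bromide is used promptly without storage.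

Step 4
Reactants: 2 3-methoxy-4-(triisopropylsilyloxy)benzaldehyde; 5 (2-carboxyethyl)triphenylphosphonium bromide
Product: 7 (E)-4-[3-methoxy-4-(triisopropylsilyloxy)phenyl]but-3-enoic acid, via sodium carboxylate ylide 6 (not isolated)
Conditions: 5, NaHMDS (2.2 equiv), THF, −78 °C; then 2, −78 °C to rt; cold 1 M HCl to pH 3
Reagents that add atoms: sodium bis(trimethylsilyl)amide, [Na+].C[Si](C)(C)[N-][Si](C)(C)C (sodium, in intermediate 6 only)
Why: Wittig olefination with the carboxylate-bearing ylide 6; ylides of this type are known to give (E)-4-arylbut-3-enoic acids from aromatic aldehydes, and the new alkene stays conjugated to the arene and not to the carboxyl.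

Step 5
Reactants: 7 (E)-4-[3-methoxy-4-(triisopropylsilyloxy)phenyl]but-3-enoic acid; 8 (R)-4-benzyloxazolidin-2-one
Product: 10 (R)-4-benzyl-3-[(E)-4-[3-methoxy-4-(triisopropylsilyloxy)phenyl]but-3-enoyl]oxazolidin-2-one, via mixed pivalic anhydride 9 (not isolated)
Conditions: PivCl, Et3N, THF, −20 °C; then 8, LiCl, −20 °C to rt
Reagents that add atoms: pivaloyl chloride, CC(C)(C)C(=O)Cl (pivaloyl group, in intermediate 9 only)
Why: N-Acylation of the oxazolidinone through the mixed pivalic anhydride under the LiCl/Et3N protocol, which avoids strong base and so avoids migration of the styrenyl double bond.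

Step 6
Reactants: 10 (R)-4-benzyl-3-[(E)-4-[3-methoxy-4-(triisopropylsilyloxy)phenyl]but-3-enoyl]oxazolidin-2-one; 4 [4-(bromomethyl)-2-methoxyphenoxy]triisopropylsilane
Product: 12 (R)-4-benzyl-3-[(R,E)-2-[3-methoxy-4-(triisopropylsilyloxy)benzyl]-4-[3-methoxy-4-(triisopropylsilyloxy)phenyl]but-3-enoyl]oxazolidin-2-one, via sodium Z-dienolate 11 (not isolated)
Conditions: NaHMDS, THF, −78 °C; then 4, −78 to −40 °C
Reagents that add atoms: sodium bis(trimethylsilyl)amide, [Na+].C[Si](C)(C)[N-][Si](C)(C)C (sodium, in intermediate 11 only)
Why: Evans-type diastereoselective alkylation: the chelated Z-dienolate 11 is attacked at its α-carbon on the face opposite the benzyl group of the auxiliary, which sets C4 as (R); α-attack is the normal course for metal dienolates and leaves the E-styrene in place.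

Step 7
Reactants: 12 (R)-4-benzyl-3-[(R,E)-2-[3-methoxy-4-(triisopropylsilyloxy)benzyl]-4-[3-methoxy-4-(triisopropylsilyloxy)phenyl]but-3-enoyl]oxazolidin-2-one
Product: 13 (R,E)-2-[3-methoxy-4-(triisopropylsilyloxy)benzyl]-4-[3-methoxy-4-(triisopropylsilyloxy)phenyl]but-3-en-1-ol
Conditions: LiBH4, MeOH (1.1 equiv), Et2O–THF, 0 °C
Reagents that add atoms: none
Why: Reductive cleavage of the imide by LiBH4 (hydride attack at the exocyclic carbonyl) releases the primary alcohol without touching C4 or the alkene, and auxiliary 8 is recovered.

Step 8
Reactants: 13 (R,E)-2-[3-methoxy-4-(triisopropylsilyloxy)benzyl]-4-[3-methoxy-4-(triisopropylsilyloxy)phenyl]but-3-en-1-ol; 14 carbon monoxide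
Product: 15 (S)-[3-methoxy-4-(triisopropylsilyloxy)phenyl]{(3S,4R)-4-[3-methoxy-4-(triisopropylsilyloxy)benzyl]-2-oxotetrahydrofuran-3-yl}methyl acetate
Conditions: Pd(OAc)2 (10 mol%), PhI(OAc)2 (2 equiv), CO (1 atm), MeCN–toluene, 25 °C
Reagents that add atoms: (diacetoxyiodo)benzene, CC(=O)OI(OC(C)=O)c1ccccc1
Why: Proposed new method: Pd(OAc)2 and CO should turn the C5 hydroxyl of 13 into an alkoxycarbonylpalladium acetate of divalent palladium, which inserts the tethered (E)-styrene by syn carbopalladation (C2–C3 formed, palladium on benzylic C7′), after which PhI(OAc)2 oxidises the benzylpalladium to tetravalent palladium and acetate displaces the metal at C7′ with inversion before C3–H can undergo β-hydride elimination; the closest known reaction types are the palladium-catalysed intramolecular alkoxycarbonylation of homoallylic and homopropargylic alcohols to γ-butyrolactones through alkoxycarbonylpalladium insertion, and the PhI(OAc)2-driven alkene difunctionalisations (diacetoxylation, aminoacetoxylation) that pass from divalent to tetravalent palladium. The γ-lactone is the only ring closed, in the 5-exo-trig mode; 6-endo closure is disfavoured by the short tether and by η3-benzyl stabilisation of palladium at C7′. C3 is set relative to C4 during insertion: in the envelope-like transition state the C4 arylmethyl group sits pseudo-equatorial and away from the palladium-bearing C7′ terminus, since the alternative eclipses the two, and this gives the trans-3,4 lactone. C7′ is set relative to C3 by syn insertion followed by invertive C–O bond formation, a net anti addition of C2 and acetate across the E-alkene that corresponds to the (3S,7′S) arrangement. If the sequence began instead with anti acetoxypalladation at C7′ followed by CO insertion and lactonisation, the same three bonds and the same anti relationship would result. The step needs chemoselectivity for alkoxycarbonylation over oxypalladation and alcohol oxidation; this is helped by the CO atmosphere and by the fact that the hydroxyl can reach the alkene only through a 4-exo mode or a stereoelectronically poor 5-endo mode, and the silylated phenols leave no free phenol for the iodine oxidant to dearomatise.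

Step 9
Reactants: 15 (S)-[3-methoxy-4-(triisopropylsilyloxy)phenyl]{(3S,4R)-4-[3-methoxy-4-(triisopropylsilyloxy)benzyl]-2-oxotetrahydrofuran-3-yl}methyl acetate
Product: 16 (3S,4R)-3-{(S)-hydroxy[3-methoxy-4-(triisopropylsilyloxy)phenyl]methyl}-4-[3-methoxy-4-(triisopropylsilyloxy)benzyl]dihydrofuran-2(3H)-one
Conditions: K2CO3 (0.3 equiv), MeOH–THF, 0 °C; aq. NH4Cl
Reagents that add atoms: none
Why: Base-catalysed transesterification (methanolysis) of the secondary acetate; at 0 °C with substoichiometric carbonate, acyl exchange should be faster than deprotonation at C3, and the aryl silyl ethers stay on so that no para-phenoxide can expel the acetate.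

Step 10
Reactants: 16 (3S,4R)-3-{(S)-hydroxy[3-methoxy-4-(triisopropylsilyloxy)phenyl]methyl}-4-[3-methoxy-4-(triisopropylsilyloxy)benzyl]dihydrofuran-2(3H)-one
Product: 17 (3S,4R)-3-[(S)-hydroxy(4-hydroxy-3-methoxyphenyl)methyl]-4-(4-hydroxy-3-methoxybenzyl)dihydrofuran-2(3H)-one
Conditions: TBAF, AcOH (1:1), THF, 0 °C
Reagents that add atoms: none
Why: Fluoride-mediated cleavage of the two aryl silyl ethers; buffering with acetic acid keeps the liberated phenols protonated, so retro-aldol cleavage and quinone methide formation at C7′ are avoided and C3, C4 and C7′ are untouched.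

## Compound list

1 | vanillin (4-hydroxy-3-methoxybenzaldehyde) | COc1cc(C=O)ccc1O | starting material
2 | 3-methoxy-4-(triisopropylsilyloxy)benzaldehyde | COc1cc(C=O)ccc1O[Si](C(C)C)(C(C)C)C(C)C | intermediate
3 | [3-methoxy-4-(triisopropylsilyloxy)phenyl]methanol | COc1cc(CO)ccc1O[Si](C(C)C)(C(C)C)C(C)C | intermediate
4 | [4-(bromomethyl)-2-methoxyphenoxy]triisopropylsilane | COc1cc(CBr)ccc1O[Si](C(C)C)(C(C)C)C(C)C | intermediate
5 | (2-carboxyethyl)triphenylphosphonium bromide | OC(=O)CC[P+](c1ccccc1)(c1ccccc1)c1ccccc1.[Br-] | starting material
6 | sodium 3-(triphenylphosphoranylidene)propanoate (carboxylate ylide) | [Na+].[O-]C(=O)CC=P(c1ccccc1)(c1ccccc1)c1ccccc1 | intermediate (not isolated)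
7 | (E)-4-[3-methoxy-4-(triisopropylsilyloxy)phenyl]but-3-enoic acid | OC(=O)C/C=C/c1ccc(O[Si](C(C)C)(C(C)C)C(C)C)c(OC)c1 | intermediate
8 | (R)-4-benzyloxazolidin-2-one | O=C1N[C@H](Cc2ccccc2)CO1 | starting material
9 | (E)-4-[3-methoxy-4-(triisopropylsilyloxy)phenyl]but-3-enoic pivalic anhydride | CC(C)(C)C(=O)OC(=O)C/C=C/c1ccc(O[Si](C(C)C)(C(C)C)C(C)C)c(OC)c1 | intermediate (not isolated)
10 | (R)-4-benzyl-3-[(E)-4-[3-methoxy-4-(triisopropylsilyloxy)phenyl]but-3-enoyl]oxazolidin-2-one | O=C(C/C=C/c1ccc(O[Si](C(C)C)(C(C)C)C(C)C)c(OC)c1)N1[C@H](Cc2ccccc2)COC1=O | intermediate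
11 | sodium (1Z,3E)-dienolate of 10 | [Na+].[O-]/C(=C\C=C\c1ccc(O[Si](C(C)C)(C(C)C)C(C)C)c(OC)c1)N1[C@H](Cc2ccccc2)COC1=O | intermediate (not isolated)
12 | (R)-4-benzyl-3-[(R,E)-2-[3-methoxy-4-(triisopropylsilyloxy)benzyl]-4-[3-methoxy-4-(triisopropylsilyloxy)phenyl]but-3-enoyl]oxazolidin-2-one | COc1cc(C[C@@H](C(=O)N2[C@H](Cc3ccccc3)COC2=O)/C=C/c2ccc(O[Si](C(C)C)(C(C)C)C(C)C)c(OC)c2)ccc1O[Si](C(C)C)(C(C)C)C(C)C | intermediate
13 | (R,E)-2-[3-methoxy-4-(triisopropylsilyloxy)benzyl]-4-[3-methoxy-4-(triisopropylsilyloxy)phenyl]but-3-en-1-ol | COc1cc(C[C@@H](CO)/C=C/c2ccc(O[Si](C(C)C)(C(C)C)C(C)C)c(OC)c2)ccc1O[Si](C(C)C)(C(C)C)C(C)C | intermediate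
14 | carbon monoxide | [C-]#[O+] | starting material
15 | (S)-[3-methoxy-4-(triisopropylsilyloxy)phenyl]{(3S,4R)-4-[3-methoxy-4-(triisopropylsilyloxy)benzyl]-2-oxotetrahydrofuran-3-yl}methyl acetate | COc1cc(C[C@H]2COC(=O)[C@@H]2[C@H](OC(C)=O)c2ccc(O[Si](C(C)C)(C(C)C)C(C)C)c(OC)c2)ccc1O[Si](C(C)C)(C(C)C)C(C)C | intermediate
16 | (3S,4R)-3-{(S)-hydroxy[3-methoxy-4-(triisopropylsilyloxy)phenyl]methyl}-4-[3-methoxy-4-(triisopropylsilyloxy)benzyl]dihydrofuran-2(3H)-one | COc1cc(C[C@H]2COC(=O)[C@@H]2[C@H](O)c2ccc(O[Si](C(C)C)(C(C)C)C(C)C)c(OC)c2)ccc1O[Si](C(C)C)(C(C)C)C(C)C | intermediate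
17 | (3S,4R)-3-[(S)-hydroxy(4-hydroxy-3-methoxyphenyl)methyl]-4-(4-hydroxy-3-methoxybenzyl)dihydrofuran-2(3H)-one | COc1cc(C[C@H]2COC(=O)[C@@H]2[C@H](O)c2ccc(O)c(OC)c2)ccc1O | target

## Step count and risks

Total: 10 steps. Longest linear sequence: 8 steps (1 → 2 → 7 → 10 → 12 → 13 → 15 → 16 → 17). The branch 2 → 3 → 4 joins at step 6 and is equally long.

**Step 8 (key step, proposed new method).** Several processes can divert it:
- β-hydride elimination at C3–H outrunning oxidation of the benzylpalladium, which gives loss of the C7′ oxygenation instead of C–O bond formation;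
- ionisation of the electron-rich benzylic tetravalent palladium intermediate before acetate attacks, which erodes the C7′ configuration;
- insufficient facial discrimination by the single C4 substituent;
- competing alcohol oxidation, 5-endo oxypalladation, or attack of the iodine oxidant on the electron-rich arenes.

The fallback uses only known chemistry and forms C3–C7′ by an aldol reaction instead. It sets out from 8, 4 and 2 and returns at 16. Mono-tert-butyl succinate is coupled to 8 (PivCl, Et3N, LiCl) to give the succinoyl imide F1. Its sodium enolate is alkylated with 4 to give the (R)-arylmethyl imide F2. LiBH4 gives the hydroxy tert-butyl ester F3, which p-TsOH closes to the (R)-β-(arylmethyl)butyrolactone F4. The lithium enolate of F4 (LiHMDS, THF, −78 °C) is added to aldehyde 2. This should give the trans lactone 16 together with its C7′ epimer F5, from which 16 is separated by chromatography. Steps 9 and 10 are reduced to step 10. Material lost to β-hydride elimination alone could also be rescued by the conjugate borylation–oxidation sequence described under step 9.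

**Step 6.** The aryl-conjugated dienolate 11 is more stabilised than a simple imide enolate. Sluggish alkylation, leakage to γ-attack, or migration or epimerisation through re-deprotonation of the doubly activated product are the likely failures, aggravated by decomposition of the electron-rich bromide while it waits. The fallback installs the styrene after the stereocentre. It sets out from 8, 4 and 2 and returns at 13. Auxiliary 8 is acylated with (E)-but-2-enoyl chloride to give the crotonyl imide F6. Deconjugative α-alkylation of its sodium dienolate with 4 gives the α-(arylmethyl)but-3-enoyl imide F7. LiBH4 gives the (R)-2-(arylmethyl)but-3-en-1-ol F8. Aldehyde 2 is methylenated (Ph3P=CH2) to give the styrene F9. Cross-metathesis of F8 with F9 (second-generation Grubbs catalyst) gives 13.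

**Step 9.** The acetate sits β to the lactone carbonyl. Base-induced elimination of acetic acid across C3–C7′, or premature loss of the C7′-aryl silyl group followed by quinone methide ionisation, could compete with methanolysis. The fallback turns the elimination into the route. It sets out from 15 and returns at 16. DBU in toluene gives the (E)-benzylidene lactone F10. Copper-catalysed conjugate borylation (CuCl, a chiral bisphosphine, B2pin2, NaOtBu, MeOH) adds boron to C7′ under ligand control, with protonation at C3 placing C7′ trans to the C4 substituent, to give the C7′ pinacol boronate F11. NaBO3·4H2O oxidises the C–B bond with retention to give 16.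

**Step 10.** If the fluoride medium is not kept buffered, a phenoxide or C7′ alkoxide can start retro-aldol fragmentation or C7′ epimerisation through a quinone methide. The fallback reverses the order of the endgame so that C7′ stays acylated during desilylation and no base is needed afterwards. It sets out from 15 and returns at 17. Et3N·3HF in THF, a weakly acidic fluoride source that leaves the phenols protonated, removes both silyl groups to give the diphenol acetate F12. A lipase in pH 7 phosphate buffer with a cosolvent then hydrolyses the C7′ acetate to give 17 without any added base.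

## Further compounds

F1 | step 8 | tert-butyl 4-[(R)-4-benzyl-2-oxooxazolidin-3-yl]-4-oxobutanoate | CC(C)(C)OC(=O)CCC(=O)N1[C@H](Cc2ccccc2)COC1=O
F2 | step 8 | tert-butyl (R)-4-[(R)-4-benzyl-2-oxooxazolidin-3-yl]-3-[3-methoxy-4-(triisopropylsilyloxy)benzyl]-4-oxobutanoate | COc1cc(C[C@H](CC(=O)OC(C)(C)C)C(=O)N2[C@H](Cc3ccccc3)COC2=O)ccc1O[Si](C(C)C)(C(C)C)C(C)C
F3 | step 8 | tert-butyl (R)-4-hydroxy-3-[3-methoxy-4-(triisopropylsilyloxy)benzyl]butanoate | COc1cc(C[C@H](CC(=O)OC(C)(C)C)CO)ccc1O[Si](C(C)C)(C(C)C)C(C)C
F4 | step 8 | (R)-4-[3-methoxy-4-(triisopropylsilyloxy)benzyl]dihydrofuran-2(3H)-one | COc1cc(C[C@H]2COC(=O)C2)ccc1O[Si](C(C)C)(C(C)C)C(C)C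
F5 | step 8 | (3S,4R)-3-{(R)-hydroxy[3-methoxy-4-(triisopropylsilyloxy)phenyl]methyl}-4-[3-methoxy-4-(triisopropylsilyloxy)benzyl]dihydrofuran-2(3H)-one (C7′ epimer of 16) | COc1cc(C[C@H]2COC(=O)[C@@H]2[C@@H](O)c2ccc(O[Si](C(C)C)(C(C)C)C(C)C)c(OC)c2)ccc1O[Si](C(C)C)(C(C)C)C(C)C
F6 | step 6 | (R)-4-benzyl-3-[(E)-but-2-enoyl]oxazolidin-2-one | C/C=C/C(=O)N1[C@H](Cc2ccccc2)COC1=O
F7 | step 6 | (R)-4-benzyl-3-[(R)-2-[3-methoxy-4-(triisopropylsilyloxy)benzyl]but-3-enoyl]oxazolidin-2-one | COc1cc(C[C@@H](C(=O)N2[C@H](Cc3ccccc3)COC2=O)C=C)ccc1O[Si](C(C)C)(C(C)C)C(C)C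
F8 | step 6 | (R)-2-[3-methoxy-4-(triisopropylsilyloxy)benzyl]but-3-en-1-ol | COc1cc(C[C@@H](CO)C=C)ccc1O[Si](C(C)C)(C(C)C)C(C)C
F9 | step 6 | triisopropyl(2-methoxy-4-vinylphenoxy)silane | COc1cc(C=C)ccc1O[Si](C(C)C)(C(C)C)C(C)C
F10 | step 9 | (R,E)-4-[3-methoxy-4-(triisopropylsilyloxy)benzyl]-3-[3-methoxy-4-(triisopropylsilyloxy)benzylidene]dihydrofuran-2(3H)-one | COc1cc(C[C@H]2COC(=O)/C2=C/c3ccc(O[Si](C(C)C)(C(C)C)C(C)C)c(OC)c3)ccc1O[Si](C(C)C)(C(C)C)C(C)C
F11 | step 9 | (3R,4R)-3-{(S)-[3-methoxy-4-(triisopropylsilyloxy)phenyl](4,4,5,5-tetramethyl-1,3,2-dioxaborolan-2-yl)methyl}-4-[3-methoxy-4-(triisopropylsilyloxy)benzyl]dihydrofuran-2(3H)-one | COc1cc(C[C@H]2COC(=O)[C@@H]2[C@H](B3OC(C)(C)C(C)(C)O3)c4ccc(O[Si](C(C)C)(C(C)C)C(C)C)c(OC)c4)ccc1O[Si](C(C)C)(C(C)C)C(C)C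
F12 | step 10 | (S)-(4-hydroxy-3-methoxyphenyl)[(3S,4R)-4-(4-hydroxy-3-methoxybenzyl)-2-oxotetrahydrofuran-3-yl]methyl acetate | COc1cc(C[C@H]2COC(=O)[C@@H]2[C@H](OC(C)=O)c2ccc(O)c(OC)c2)ccc1O
A1 | alternative 1 | (E)-ferulic acid | COc1cc(/C=C/C(=O)O)ccc1O
A2 | alternative 1 | cis-fused exo,exo-4,8-bis(4-hydroxy-3-methoxyphenyl)-3,7-dioxabicyclo[3.3.0]octane-2,6-dione (enantiomer that maps onto the target; formed as the racemate) | COc1cc(ccc1O)[C@@H]1[C@H]2C(=O)O[C@H](c3ccc(O)c(OC)c3)[C@H]2C(=O)O1
A3 | alternative 2 | (4-allyl-2-methoxyphenoxy)(tert-butyl)dimethylsilane (O-silyl eugenol) | COc1cc(CC=C)ccc1O[Si](C)(C)C(C)(C)C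
A4 | alternative 2 | 3-[4-(tert-butyldimethylsilyloxy)-3-methoxybenzyl]cyclobutan-1-one | COc1cc(CC2CC(=O)C2)ccc1O[Si](C)(C)C(C)(C)C
A5 | alternative 2 | (R)-4-[4-(tert-butyldimethylsilyloxy)-3-methoxybenzyl]dihydrofuran-2(3H)-one | COc1cc(C[C@H]2COC(=O)C2)ccc1O[Si](C)(C)C(C)(C)C
A6 | alternative 3 | 4-(tert-butyldimethylsilyloxy)-3-methoxybenzaldehyde | COc1cc(C=O)ccc1O[Si](C)(C)C(C)(C)C
A7 | alternative 3 | (S)-4-benzyl-3-[(E)-4-[4-(tert-butyldimethylsilyloxy)-3-methoxyphenyl]but-3-enoyl]oxazolidin-2-one | O=C(C/C=C/c1ccc(O[Si](C)(C)C(C)(C)C)c(OC)c1)N1[C@@H](Cc2ccccc2)COC1=O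
A8 | alternative 3 | iodomethyl (2S,3S)-3-(tert-butyldimethylsilyloxy)-3-[4-(tert-butyldimethylsilyloxy)-3-methoxyphenyl]-2-[(E)-2-[4-(tert-butyldimethylsilyloxy)-3-methoxyphenyl]vinyl]propanoate | ICOC(=O)[C@@H](/C=C/c1ccc(O[Si](C)(C)C(C)(C)C)c(OC)c1)[C@H](O[Si](C)(C)C(C)(C)C)c1ccc(O[Si](C)(C)C(C)(C)C)c(OC)c1
A9 | alternative 3 | (3S,4R)-3-{(S)-(tert-butyldimethylsilyloxy)[4-(tert-butyldimethylsilyloxy)-3-methoxyphenyl]methyl}-4-[4-(tert-butyldimethylsilyloxy)-3-methoxybenzyl]dihydrofuran-2(3H)-one | COc1cc(C[C@H]2COC(=O)[C@@H]2[C@H](O[Si](C)(C)C(C)(C)C)c2ccc(O[Si](C)(C)C(C)(C)C)c(OC)c2)ccc1O[Si](C)(C)C(C)(C)C
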